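**Retrosynthetic overview**
1. Ardisiphenol D ⇒ (O–Si cleavage, O‑acetylation) 2‑methoxy‑6‑tridecyl‑4‑(triisopropylsilyloxy)phenol. The two hydroquinone oxygens are never free together, so the hindered one takes the acetyl group without a selectivity problem.
2. That phenol ⇒ one‑pot 1,2‑difunctionalisation of 3‑methoxy‑5‑(triisopropylsilyloxy)benzyne. Tridecyllithium makes the aryl–CH2 bond, and the aryl anion left beside it takes up oxygen (B(OMe)3, then H2O2).
3. Enabling feature: in the single benzene ring the chain‑bearing carbon C6, the acetoxy carbon C1 and the methoxy carbon C2 are contiguous. C6≡C1 can therefore be an aryne with the C2 methoxy oxygen right beside it, and this oxygen sends the carbon nucleophile to C6 and the charge (later the oxygen) to C1.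
4. The aryne ⇒ TIPS ether of 3‑fluoro‑5‑methoxyphenol (lithiation at the C–H between F and OMe, loss of LiF). The C13 part ⇒ 1‑bromotridecane.
5. No ring is formed. The benzene ring is bought 1,3,5‑trisubstituted and leaves the key step with all four substituent positions filled.

Key step: step 3

Remark: the target is achiral, so no step has to set or protect a stereocentre.

**Step 1**
Reactants: 1 3‑fluoro‑5‑methoxyphenol
Product: 2 (3‑fluoro‑5‑methoxyphenoxy)triisopropylsilane
Conditions: TIPSCl (1.1 equiv), imidazole (2 equiv), DMF, rt
Reagents that add atoms: triisopropylsilyl chloride (TIPSCl), CC(C)[Si](Cl)(C(C)C)C(C)C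
Why: Imidazole‑promoted silylation of a phenol; the bulky TIPS ether survives alkyllithiums, shields its own two ortho positions and marks this oxygen as the one that ends up free.

**Step 2**
Reactants: 3 1‑bromotridecane
Product: 4 tridecyllithium (kept as a filtered, titrated ether solution)
Conditions: Li wire (about 1% Na, excess), Et2O, −10 °C, argon, slow addition of 3
Reagents that add atoms: lithium metal, [Li]
Why: Reductive lithiation of a primary alkyl bromide with lithium metal in ether is the classical preparation of n‑alkyllithiums, and low temperature with slow addition limits Wurtz coupling.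

**Step 3**
Reactants: 2 (3‑fluoro‑5‑methoxyphenoxy)triisopropylsilane; 4 tridecyllithium
Product: 9 2‑methoxy‑6‑tridecyl‑4‑(triisopropylsilyloxy)phenol, via lithiated fluoroarene 5 (not isolated), via aryne 6 (not isolated), via aryllithium 7 (not isolated), via lithium aryltrimethoxyborate 8 (not isolated)
Conditions: 4 (1.05 equiv), THF, −78 °C; cold solution cannulated into 4 (2 equiv), Et2O/THF, −20 → 0 °C; B(OMe)3 (5 equiv), −78 °C → rt; AcOH, 30% aq H2O2, 0 °C → rt; Na2S2O3 quench
Reagents that add atoms: hydrogen peroxide, OO (the phenol oxygen); trimethyl borate, COB(OC)OC (its atoms are held only in intermediate 8)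
Why: The first equivalent of 4 removes the most acidic ring proton of 2, the one flanked by F and OMe (directed ortho‑metalation; the bulky, poorly coordinating OTIPS group shields both positions next to it), and on warming 5 loses LiF to give the single aryne 6. A further equivalent of 4 adds across the triple bond (aryne carbolithiation), which forms the aryl–CH2 bond and leaves aryllithium 7; B(OMe)3 captures 7 as borate 8, and H2O2 turns 8 into the phenol by a 1,2‑shift of the aryl group from boron to oxygen. The closest known reaction type is the tandem addition of alkyllithiums to 3‑methoxybenzyne made from 3‑haloanisoles followed by an electrophilic quench, joined to the standard borylation–oxidation of aryllithiums. The step needs regioselective addition, and the σ‑withdrawing methoxy oxygen beside the triple bond secures it: it distorts the aryne so that the remote carbon is the more linear, more electrophilic and less hindered one, and attack there places the charge ortho to OMe, where induction and Li···OMe chelation stabilise it, while the more distant OTIPS group should have only a minor influence. No ring is closed and no stereocentre is formed. Capture of 6 by 5 or 7 instead of 4 is held down by the inverse addition, which keeps 4 in excess while the aryne is released.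

**Step 4**
Reactants: 9 2‑methoxy‑6‑tridecyl‑4‑(triisopropylsilyloxy)phenol
Product: 10 2‑methoxy‑6‑tridecyl‑4‑(triisopropylsilyloxy)phenyl acetate
Conditions: Ac2O (1.5 equiv), Et3N (2 equiv), DMAP (cat.), CH2Cl2, 0 °C → rt
Reagents that add atoms: acetic anhydride, CC(=O)OC(C)=O
Why: DMAP‑catalysed O‑acylation (nucleophilic catalysis) acetylates even a phenol flanked by two ortho groups, and this is the only free hydroxyl in 9, so no site selection is needed.

**Step 5**
Reactants: 10 2‑methoxy‑6‑tridecyl‑4‑(triisopropylsilyloxy)phenyl acetate
Product: 11 ardisiphenol D (4‑hydroxy‑2‑methoxy‑6‑tridecylphenyl acetate)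
Conditions: TBAF (1.2 equiv), AcOH (1.5 equiv), THF, 0 °C
Reagents that add atoms: none
Why: Fluoride‑induced cleavage of an aryl silyl ether driven by Si–F bond formation; the acetic acid buffer protonates the phenoxide as it forms, so the hindered aryl acetate should be neither cleaved nor transferred.

**Compound list**
1 | 3‑fluoro‑5‑methoxyphenol | COc1cc(O)cc(F)c1 | starting material
2 | (3‑fluoro‑5‑methoxyphenoxy)triisopropylsilane | COc1cc(F)cc(O[Si](C(C)C)(C(C)C)C(C)C)c1 | intermediate
3 | 1‑bromotridecane | CCCCCCCCCCCCCBr | starting material
4 | tridecyllithium | [Li]CCCCCCCCCCCCC | intermediate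
5 | [2‑fluoro‑6‑methoxy‑4‑(triisopropylsilyloxy)phenyl]lithium | [Li]c1c(F)cc(O[Si](C(C)C)(C(C)C)C(C)C)cc1OC | intermediate
6 | 3‑methoxy‑5‑(triisopropylsilyloxy)benzyne | COC1=CC(O[Si](C(C)C)(C(C)C)C(C)C)=CC#C1 | intermediate
7 | [2‑methoxy‑6‑tridecyl‑4‑(triisopropylsilyloxy)phenyl]lithium | [Li]c1c(CCCCCCCCCCCCC)cc(O[Si](C(C)C)(C(C)C)C(C)C)cc1OC | intermediate
8 | lithium trimethoxy[2‑methoxy‑6‑tridecyl‑4‑(triisopropylsilyloxy)phenyl]borate | [Li+].CO[B-](OC)(OC)c1c(CCCCCCCCCCCCC)cc(O[Si](C(C)C)(C(C)C)C(C)C)cc1OC | intermediate
9 | 2‑methoxy‑6‑tridecyl‑4‑(triisopropylsilyloxy)phenol | CCCCCCCCCCCCCc1cc(O[Si](C(C)C)(C(C)C)C(C)C)cc(OC)c1O | intermediate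
10 | 2‑methoxy‑6‑tridecyl‑4‑(triisopropylsilyloxy)phenyl acetate | CCCCCCCCCCCCCc1cc(O[Si](C(C)C)(C(C)C)C(C)C)cc(OC)c1OC(C)=O | intermediate
11 | ardisiphenol D | CCCCCCCCCCCCCc1cc(O)cc(OC)c1OC(C)=O | target

**Total step count:** 5
**Longest linear sequence:** 4 steps (1 → 2 → 9 → 10 → 11; the branch 3 → 4 joins at step 3 and is equally long).

**Steps most likely to fail**

Step 3. The risks are capture of the aryne by the aryllithium species instead of tridecyllithium, lithiation at a wrong ring position, and incomplete borylation of the doubly ortho‑substituted aryllithium. The fallback gives up the aryne for a cross‑coupling on a ring that already carries the oxygen. It sets out from 3 and comes back at 11.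
- 1‑Bromotridecane 3 would be converted with zinc dust and LiCl in THF into tridecylzinc bromide F1.
- Purchased 5‑bromovanillin F2 carries Br, OH and OMe on three neighbouring ring carbons. It would be acetylated (Ac2O, pyridine) to 2‑bromo‑4‑formyl‑6‑methoxyphenyl acetate F3.
- Negishi coupling of F1 with F3 (Pd(OAc)2, SPhos, THF, rt) should form the same aryl–CH2 bond and give 4‑formyl‑2‑methoxy‑6‑tridecylphenyl acetate F4.
- Baeyer–Villiger oxidation (mCPBA, CH2Cl2) should give 4‑(formyloxy)‑2‑methoxy‑6‑tridecylphenyl acetate F5.
- Brief methanolysis (NaHCO3, MeOH, 0 °C) of the unhindered and far more reactive formate should leave the flanked acetate in place and give 11.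

Step 5. The risk is loss or intermolecular transfer of the acetyl group once fluoride sets phenoxide free. The fallback replaces orthogonal protection by steric differentiation of a diacetate. It sets out from 9 and comes back at 11.
- Compound 9 would be desilylated first (TBAF, AcOH, THF, argon) to 2‑methoxy‑6‑tridecylbenzene‑1,4‑diol F6.
- F6 would be peracetylated (Ac2O, pyridine, DMAP) to 2‑methoxy‑6‑tridecyl‑1,4‑phenylene diacetate F7.
- One equivalent of pyrrolidine in CH2Cl2 at 0 °C should aminolyse the acetate that has two ortho hydrogens much faster than the one flanked by OMe and the chain, which gives 11.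

Step 2. The risks are Wurtz‑type homocoupling on the metal surface and slow attack on the ether, both of which lower the titre of the organolithium. The fallback replaces metal insertion by halogen–lithium exchange. It sets out from 3 and comes back at 4.
- A Finkelstein reaction (NaI, acetone, reflux) would give 1‑iodotridecane F8.
- Lithium–iodine exchange with tBuLi (2.1 equiv, pentane/Et2O, −78 °C) should deliver 4 cleanly in solution.

**Further compounds**
F1 | step 3 | tridecylzinc bromide | CCCCCCCCCCCCC[Zn]Br
F2 | step 3 | 5‑bromovanillin (purchased) | COc1cc(C=O)cc(Br)c1O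
F3 | step 3 | 2‑bromo‑4‑formyl‑6‑methoxyphenyl acetate | CC(=O)Oc1c(Br)cc(C=O)cc1OC
F4 | step 3 | 4‑formyl‑2‑methoxy‑6‑tridecylphenyl acetate | CCCCCCCCCCCCCc1cc(C=O)cc(OC)c1OC(C)=O
F5 | step 3 | 4‑(formyloxy)‑2‑methoxy‑6‑tridecylphenyl acetate | CCCCCCCCCCCCCc1cc(OC=O)cc(OC)c1OC(C)=O
F6 | step 5 | 2‑methoxy‑6‑tridecylbenzene‑1,4‑diol | CCCCCCCCCCCCCc1cc(O)cc(OC)c1O
F7 | step 5 | 2‑methoxy‑6‑tridecyl‑1,4‑phenylene diacetate | CCCCCCCCCCCCCc1cc(OC(C)=O)cc(OC)c1OC(C)=O
F8 | step 2 | 1‑iodotridecane | CCCCCCCCCCCCCI
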